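All runs were generated by integration on assumed constants.

Tuesday's flask, with more initiator than Thursday's, holds more product at 8.00 h: 26.7 % against 22.5 %.

all flasks: substrate 20 mM

| flask | reagent | scavenger | initiator | remark | time |
|---|---|---|---|---|---|
| Tuesday's | 22 mM | 20 mM | 0.13 mM | run made earlier |  |
| Thursday's | 22 mM | 20 mM | 0.10 mM | run made earlier |  |
| beta | 22.0 mM | 30.0 mM | 0.20 mM |  | 25 h |
| delta | 22.0 mM | 20.0 mM | 0.20 mM |  | 25 h |

| run | time / h | substrate / % | product / % |
|---|---|---|---|
| Tuesday's | 0.667 | 98.6 | 4.0 |
| Tuesday's | 1.50 | 94.0 | 5.9 |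
| Tuesday's | 3.00 | 90.7 | 9.9 |
| Tuesday's | 5.00 | 83.1 | 17.1 |
| Tuesday's | 6.00 | 77.8 | 20.5 |
| Tuesday's | 8.00 | 74.5 | 26.7 |
| Thursday's | 0.667 | 96.1 | 0.4 |
| Thursday's | 1.33 | 95.2 | 4.5 |
| Thursday's | 2.00 | 90.2 | 7.1 |
| Thursday's | 3.00 | 90.0 | 9.0 |
| Thursday's | 5.00 | 84.6 | 13.9 |
| Thursday's | 8.00 | 77.9 | 22.5 |

(scatter of a reading: 1 percentage point)

- the earlier runs were read with a standard deviation of 1 percentage point
- no earlier run changes the charge of scavenger; that part of a forecast is a guess

- part of the substrate that has reacted at the end, beta
- part of the substrate that has reacted at the end, delta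
- what raising the concentration of scavenger from its lowest to its highest value here does to the part of the substrate that has reacted (changes below 5 percentage points count as none) (no change / it rises / it falls)

So you need a rate that scales to 0.20 mM of initiator. But Tuesday's and Thursday's charge the same substrate and reagent, so comparing these two runs doesn't show whether the loss follows substrate or reagent. I take reagent, and I assume one reagent used per product. The used share of reagent's charge is then the product share times 0.909.

Read as first-order, the last point gives 0.0348 h⁻¹ for Tuesday's and 0.0286 h⁻¹ for Thursday's. Their ratio reads 1.22. The square root of the initiator ratio is 1.14, direct proportion 1.30, and the scatter allows either. I take the square root, as for a radical chain.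

Scaled and averaged, they give 0.0418 h⁻¹, the pseudo-first-order loss constant of reagent at this initiator charge. Over 25 h that reckons 64.8 % of the reagent used, which is 71.3 % of the substrate. No run varies scavenger, so I guess that figure for beta and delta alike.

The forecast differs in its ground, “first-order loss of substrate”. It gives 67 % for beta, 71 % for delta, and no change.

Beta gives 70.9 % and delta 70.9 %: no change, a change of −0.023 percentage points.

    initiator → 2 initiating radical (k = 0.00140 h⁻¹)
    substrate + initiating radical → capped initiator + first chain carrier (k = 2.50 × 10⁶ L mol⁻¹ s⁻¹)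
    reagent + first chain carrier → product + second chain carrier (k = 20000 L mol⁻¹ s⁻¹)
    substrate + second chain carrier → released group + first chain carrier (k = 86000 L mol⁻¹ s⁻¹)
    2 second chain carrier → ended chains A (k = 1.60 × 10⁸ L mol⁻¹ s⁻¹)
    2 first chain carrier → ended chains B (k = 2.20 × 10⁸ L mol⁻¹ s⁻¹)
    substrate + released group ⇌ idle adduct, settled at all times (K = 20.0 L mol⁻¹)
    scavenger + released group → scavenged by-product (k = 810 L mol⁻¹ h⁻¹)

Free scavenger at the end differs, 52.9 % of its charge in beta and 29.6 % in delta. Now take delta with 34 mM of substrate. Held at 0.0418 h⁻¹, the reckoned used share of reagent over 25 h is unchanged, and that is 41.9 % of this larger substrate charge. That neighbour flask gives 42.3 %.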